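## The problem

Neonambiquinone A (20) is a p-terphenyl built on a 1,4-benzoquinone, numbered here C1(=O), C2(OAc), C3(aryl), C4(=O), C5(H), C6(aryl), with a 4-hydroxyphenyl ring on C3 and on C6. Only two aryl–quinone C–C bonds hold the three rings together and there is no stereocentre, so nothing has to be controlled or relayed in three dimensions. The difficulty is regiochemical: one oxygen must sit on C2 and none on C5 of an otherwise symmetric 2,5-diarylquinone. The functionality is delicate: the 2-acetoxyquinone is a vinylogous mixed anhydride that gives up its acetyl group to bases, alcohols and other nucleophiles, the quinone is reducible and is a Michael acceptor at C5, and the two free phenols are oxidisable and would compete in any acylation. The phenols must therefore stay masked through ring construction, oxidation and acetylation, and the mask must come off last under conditions free of nucleophiles. The enabling feature is the triad C2(O)–C3(aryl)–C4(O), an aryl group flanked by two meta-related oxygens, with C1 para to the C4 oxygen. This is the pattern of a 2,5-diarylresorcinol whose oxygens are differentiated as OH and O-silyl, which is what a vinylketene–siloxyalkyne benzannulation delivers in one operation.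

## Retrosynthesis

20 ⇒ 19. The two benzyl C–O bonds are cut first, which leads back to bis(benzyl ether) 19. Unmasking last keeps the phenols out of the oxidation and the acetylation. A silyl mask would fall in the fluoride step, and an ester mask could not be told apart from the C2 acetate. Benzyl survives organolithium bases, heating to 110 °C, fluoride and a radical oxidant. Compound 19 has the same skeleton as 20 but no free OH. The forward step must remove both benzyl groups without acetyl transfer or addition to the quinone, which calls for a non-nucleophilic boron Lewis acid at low temperature.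

19 ⇒ 18. The acetyl C–O bond is cut to give hydroxyquinone 18. In 18 the C2 hydroxyl is the only free OH, so no selectivity among hydroxyls is needed; acetylating after debenzylation would mean telling three OH groups apart. The precursor is simpler by one acyl group. The forward step is a mild O-acylation of an acidic enol.

18 ⇒ 17. The C1 oxygen is removed, which turns 18 into 2,5-diarylresorcinol 17, a benzene with only two oxygens. Diol 17 has a mirror plane through C3 and C6, so its two free positions (C1 and C5) are equivalent, each para to one hydroxyl and ortho to the other. Oxygenation at either gives the same 1,2,4-trioxygenated ring, and the regiochemical question disappears. The neighbouring option, oxidising silyl ether 16 directly, needs the oxidant to attack a para position wedged between a triisopropylsilyloxy group and an aryl ring, and diversion to the free ortho position would lead to an ortho-quinone. The forward reaction is a Teuber oxidation that must stop at the hydroxyquinone.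

17 ⇒ 16. One resorcinol O–H is replaced by O–Si, which leads to monosilyl ether 16. This is the form in which the benzannulation delivers the ring, so the disconnection costs one routine fluoride step.

16 ⇒ 5 + 11. The central ring is cut at C3–C4 and C1–C2. This divides it into cyclobutenone 5 (C4, C5, C6, C1 and the C6 aryl) and siloxyalkyne 11 (C2, C3, the C3 aryl and the C2 oxygen). Aryl–aryl cross-coupling onto a preformed resorcinol would instead need a tetrasubstituted, differentially halogenated benzene. Here both aryl groups and two ring oxygens arrive as the ring forms, from two fragments that each carry one functional group. The forward reaction must be regiospecific in the ketene–alkyne union, and the polarisation of the ynol ether ensures that.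

5 ⇒ 4 ⇒ 1 + 2 (through 3). The four-membered ring is opened at its two ketene-derived bonds. Cyclobutenone 5 comes from dichlorocyclobutenone 4 by reductive removal of both chlorines. Compound 4 comes from the [2+2] union of arylacetylene 1 with dichloroketene 3, generated in the flask from trichloroacetyl chloride 2. The activated ketene is needed because ketene itself does not add to unactivated alkynes. The forward reaction must place the aryl group at C3 of the cyclobutenone, which the usual alkyne polarisation does.

11 ⇒ 6 + 7. The alkyne is cut between its two sp carbons. The oxygen-bearing carbon is the carbonyl carbon of benzoate 6, and the aryl-bearing carbon comes from dibromomethane 7. The sequence runs through carbenoid 8, dibromo enolate 9 and ynolate 10 in one flask, and 10 is trapped on oxygen with a bulky silyl chloride. This takes a stable commercial ester directly to the ynol ether without handling a free ynol or a ketene.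

## Roads not taken

Alternative 1: Hauser-type annulation of a sulfonyl tetronate with a nitrostyrene.
- Cut: C1–C6 and C4–C5. The butenolide 3-[4-(benzyloxy)phenyl]-4-methoxy-5-(phenylsulfonyl)furan-2(5H)-one A1 would supply C1 to C4 with all three oxygens, and nitrostyrene A2 would supply C5 and C6.
- Forward key step: the sulfonyl-bearing carbanion of A1 adds to the aryl-bearing carbon of A2, the nitronate carbon acylates the lactone carbonyl, and loss of sulfinate and nitrite gives methoxyquinone A3.
- Merits: the quinone oxidation level and the full oxygen pattern come out of the annulation, so no separate oxidation is needed. Regiochemistry follows from Michael polarity, and no heat-sensitive ynol ether is involved.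
- Weak points: A1 carries all the hard-won substitution and is itself a multistep compound. Annulations of this type are best established for benzo-fused donors. A monocyclic tetronate donor with a nitroalkene acceptor and a double elimination must compete with retro-Michael reaction and with O-acylation of the nitronate. A3 still needs its vinylogous methyl ester hydrolysed before acetylation, so the endgame is no shorter.
- Comparison: this road is better in redox economy. The chosen plan sets against it that 5 and 11 are each one or two steps from commercial compounds and that its annulation class is well documented.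

Alternative 2: Head-to-tail dimerisation of an aryl methyl diketone.
- Cut: C2–C3 and C5–C6, the same bond twice.
- Forward key step: two molecules of diketone A4 condense in dilute aqueous base, each methyl group attacking the aryl ketone of the other, to give the symmetric 2,5-diarylquinone A5.
- Merits: a single simple precursor, no organometallic reagents, and the shortest conceivable assembly of the carbon skeleton. On step count this road could equal or beat the chosen one.
- Weak points: A5 has no oxygen at C2. A later mono-oxygenation at one of two equivalent C–H positions (Thiele–Winter acetoxylation, or epoxidation and opening) has nothing in the structure to stop a second oxygenation at the other position. The double aldol condensation also competes with benzilic-acid-type rearrangement and other self-condensations, and the 4-alkoxy group makes the aryl ketone a poorer electrophile.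
- Comparison: the chosen plan sets against this brevity that the C2 oxygen is built in from the siloxyalkyne at a defined position, so nothing depends on halting an oxygenation halfway.

Alternative 3: Three-component Dötz benzannulation.
- Cut: C1–C6, C4–C5 and C1–C2, which divides the ring among the Fischer carbene complex (CO)5Cr=C(OMe)C(=CH2)Ar A6, alkyne 1 and one CO ligand.
- Forward key step: heating A6 with 1 gives 2,5-diaryl-4-methoxyphenol A7, which would then be oxidised to A5.
- Merits: insertion of a terminal alkyne is reliably regioselective, the para-dioxygen pattern arrives directly, and the alkyne partner is the same compound 1 used here. This benzannulation is arguably better documented for arylalkynes than the siloxyalkyne benzannulation is for aryl-substituted ynol ethers.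
- Weak points: the chromium complex is stoichiometric and takes several steps to make. More seriously, the road converges on A5 and inherits the same unsolved mono-oxygenation at C2 as Alternative 2, after more steps.
- Comparison: the chosen plan sets against the stronger precedent a metal-free key step, shorter fragment syntheses and the third oxygen in place from the start.

Key step: step 4

## Route

Remark: positional labels C1–C6 refer throughout to the quinone ring of 20 as defined above. Compound 20 is achiral; the only stereogenic carbon on the way (in 13) is racemic and is destroyed in the same flask.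

Step 1
Reactants: 1 1-(benzyloxy)-4-ethynylbenzene; 2 trichloroacetyl chloride
Product: 4 3-[4-(benzyloxy)phenyl]-4,4-dichlorocyclobut-2-en-1-one, via dichloroketene 3 (not isolated)
Conditions: Zn(Cu), Et2O–DME, rt, slow addition of 2
Reagents that add atoms: none
Why: Zinc dechlorinates 2 to dichloroketene 3, which adds to the terminal alkyne in a thermal ketene–alkyne [2+2] cycloaddition; the unsubstituted alkyne carbon bonds to the ketene carbonyl carbon, so the aryl group ends up at C3 of the cyclobutenone. Any 2,4-dichloro isomer formed by allylic chloride shift converges on the same product in step 2.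

Step 2
Reactants: 4 3-[4-(benzyloxy)phenyl]-4,4-dichlorocyclobut-2-en-1-one
Product: 5 3-[4-(benzyloxy)phenyl]cyclobut-2-en-1-one
Conditions: Zn, AcOH, TMEDA, EtOH, 0 °C to rt
Reagents that add atoms: none
Why: Reductive dehalogenation of the α,α-dichloro ketone by zinc, through zinc enolates that are protonated, removes both chlorines; the amine-buffered medium should prevent over-reduction and acid-induced ring opening, and the aryl benzyl ether is inert.

Step 3
Reactants: 6 methyl 4-(benzyloxy)benzoate; 7 dibromomethane
Product: 11 {[4-(benzyloxy)phenyl]ethynyloxy}triisopropylsilane, via dibromomethyllithium 8 (not isolated), via dibromo enolate 9 (not isolated), via lithium ynolate 10 (not isolated)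
Conditions: 7, lithium 2,2,6,6-tetramethylpiperidide (from 2,2,6,6-tetramethylpiperidine and n-BuLi, 2 equiv), THF, −78 °C; n-BuLi, −78 °C to rt; i-Pr3SiCl, −78 to 0 °C
Reagents that add atoms: triisopropylsilyl chloride CC(C)[Si](Cl)(C(C)C)C(C)C
Why: Kowalski ester homologation: carbenoid 8 adds to the ester, and after loss of methoxide and enolisation, enolate 9 undergoes bromine–lithium exchange and a 1,2-aryl shift to ynolate 10. The bulky silyl chloride should silylate 10 on oxygen, where smaller silyl chlorides give silylketenes; the benzyl ether tolerates the bases at low temperature.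

Step 4
Reactants: 5 3-[4-(benzyloxy)phenyl]cyclobut-2-en-1-one; 11 {[4-(benzyloxy)phenyl]ethynyloxy}triisopropylsilane
Product: 16 2,5-bis[4-(benzyloxy)phenyl]-3-[(triisopropylsilyl)oxy]phenol, via vinylketene 12 (not isolated), via vinylcyclobutenone 13 (not isolated), via dienylketene 14 (not isolated), via cyclohexadienone 15 (not isolated)
Conditions: 11 (1.3 equiv), degassed PhMe, 80 °C then 110 °C, sealed vessel
Reagents that add atoms: none
Why: Danheiser benzannulation, whose closest known form is the union of 3-substituted cyclobutenones with triisopropylsiloxyalkynes to resorcinol monosilyl ethers. At 80 °C cyclobutenone 5 opens reversibly by 4π electrocyclic ring opening to vinylketene 12, which the electron-rich alkyne 11 captures in a ketene–alkyne [2+2] cycloaddition to give 4-vinylcyclobutenone 13. A second 4π opening of 13 gives dienylketene 14; because this opening is reversible, the material is drained through the isomer that holds the vinyl group cis to the ketene carbon. The six-membered ring then closes by thermal disrotatory 6π electrocyclisation between the ketene carbon and the terminal CH2 (the C4–C5 bond) to cyclohexadienone 15, which enolises to phenol 16. The one selectivity needed is the orientation of the [2+2] step: the silyloxy oxygen polarises the alkyne so that its aryl-bearing carbon is the nucleophile and bonds to the ketene carbonyl carbon (C3–C4), while the oxygen-bearing carbon bonds to the ketene α-carbon (C1–C2), which places the aryl group between OH and OSi. No stereocentre is present in 16, and the one in 13 is racemic and is erased on ring opening. The benzyl ethers and the Si–O bond are inert to neutral heating, and the slight excess of 11 should limit acylation of 16 by 12.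

Step 5
Reactants: 16 2,5-bis[4-(benzyloxy)phenyl]-3-[(triisopropylsilyl)oxy]phenol
Product: 17 2,5-bis[4-(benzyloxy)phenyl]benzene-1,3-diol
Conditions: Bu4NF, AcOH, THF, 0 °C
Reagents that add atoms: none
Why: Fluoride-mediated desilylation of the aryl silyl ether; the acetic acid buffer keeps the electron-rich resorcinol protonated and so protects it from air oxidation, and the benzyl ethers are untouched.

Step 6
Reactants: 17 2,5-bis[4-(benzyloxy)phenyl]benzene-1,3-diol
Product: 18 3,6-bis[4-(benzyloxy)phenyl]-2-hydroxycyclohexa-2,5-diene-1,4-dione
Conditions: ON(SO3K)2 (2 equiv), KH2PO4, acetone–H2O, rt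
Reagents that add atoms: potassium nitrosodisulfonate ON(SO3K)2 [O]N(S(=O)(=O)[O-])S(=O)(=O)[O-].[K+].[K+]
Why: Teuber oxidation: hydrogen abstraction gives the phenoxyl radical, a second nitrosodisulfonate radical couples at the free position para to that oxygen, and loss of imidodisulfonate gives the quinone with the remaining hydroxyl at C2. Because 17 is mirror-symmetric, attack at either free position gives the same product; aryl benzyl ethers are not oxidised by this reagent.

Step 7
Reactants: 18 3,6-bis[4-(benzyloxy)phenyl]-2-hydroxycyclohexa-2,5-diene-1,4-dione
Product: 19 2,5-bis[4-(benzyloxy)phenyl]-3,6-dioxocyclohexa-1,4-dien-1-yl acetate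
Conditions: Ac2O, pyridine, CH2Cl2, 0 °C
Reagents that add atoms: acetic anhydride CC(=O)OC(C)=O
Why: O-acylation of the acidic hydroxyquinone, the only free hydroxyl at this stage; base-mediated rather than acid-catalysed conditions avoid Thiele–Winter acetoxylation at C5.

Step 8
Reactants: 19 2,5-bis[4-(benzyloxy)phenyl]-3,6-dioxocyclohexa-1,4-dien-1-yl acetate
Product: 20 neonambiquinone A [2,5-bis(4-hydroxyphenyl)-3,6-dioxocyclohexa-1,4-dien-1-yl acetate]
Conditions: BCl3, pentamethylbenzene, CH2Cl2, −78 °C; pH 7 phosphate buffer quench at −78 °C
Reagents that add atoms: none
Why: Lewis-acid debenzylation of aryl benzyl ethers with pentamethylbenzene as a non-basic benzyl-cation trap; the conditions are non-nucleophilic and non-reducing, so the acetoxyquinone should survive, and the neutral cold quench avoids acid-catalysed acetyl transfer.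

## Compound list

1 | 1-(benzyloxy)-4-ethynylbenzene | C#Cc1ccc(OCc2ccccc2)cc1 | starting material
2 | trichloroacetyl chloride | O=C(Cl)C(Cl)(Cl)Cl | starting material
3 | dichloroketene | O=C=C(Cl)Cl | intermediate
4 | 3-[4-(benzyloxy)phenyl]-4,4-dichlorocyclobut-2-en-1-one | O=C1C=C(c2ccc(OCc3ccccc3)cc2)C1(Cl)Cl | intermediate
5 | 3-[4-(benzyloxy)phenyl]cyclobut-2-en-1-one | O=C1C=C(c2ccc(OCc3ccccc3)cc2)C1 | intermediate
6 | methyl 4-(benzyloxy)benzoate | COC(=O)c1ccc(OCc2ccccc2)cc1 | starting material
7 | dibromomethane | BrCBr | starting material
8 | dibromomethyllithium | [Li]C(Br)Br | intermediate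
9 | lithium 1-[4-(benzyloxy)phenyl]-2,2-dibromoethen-1-olate | [Li+].[O-]C(=C(Br)Br)c1ccc(OCc2ccccc2)cc1 | intermediate
10 | lithium 2-[4-(benzyloxy)phenyl]ethyn-1-olate | [Li+].[O-]C#Cc1ccc(OCc2ccccc2)cc1 | intermediate
11 | {[4-(benzyloxy)phenyl]ethynyloxy}triisopropylsilane | CC(C)[Si](OC#Cc1ccc(OCc2ccccc2)cc1)(C(C)C)C(C)C | intermediate
12 | 3-[4-(benzyloxy)phenyl]buta-1,3-dien-1-one (vinylketene) | O=C=CC(=C)c1ccc(OCc2ccccc2)cc1 | intermediate
13 | 2-[4-(benzyloxy)phenyl]-4-{1-[4-(benzyloxy)phenyl]ethenyl}-3-[(triisopropylsilyl)oxy]cyclobut-2-en-1-one (racemic) | O=C1C(c2ccc(OCc3ccccc3)cc2)=C(O[Si](C(C)C)(C(C)C)C(C)C)C1C(=C)c1ccc(OCc2ccccc2)cc1 | intermediate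
14 | (3E)-2,5-bis[4-(benzyloxy)phenyl]-3-[(triisopropylsilyl)oxy]hexa-1,3,5-trien-1-one (ketene carbon and vinyl group cis) | O=C=C(c1ccc(OCc2ccccc2)cc1)\C(O[Si](C(C)C)(C(C)C)C(C)C)=C/C(=C)c1ccc(OCc2ccccc2)cc1 | intermediate
15 | 2,5-bis[4-(benzyloxy)phenyl]-3-[(triisopropylsilyl)oxy]cyclohexa-2,4-dien-1-one | O=C1CC(c2ccc(OCc3ccccc3)cc2)=CC(O[Si](C(C)C)(C(C)C)C(C)C)=C1c1ccc(OCc2ccccc2)cc1 | intermediate
16 | 2,5-bis[4-(benzyloxy)phenyl]-3-[(triisopropylsilyl)oxy]phenol | Oc1cc(-c2ccc(OCc3ccccc3)cc2)cc(O[Si](C(C)C)(C(C)C)C(C)C)c1-c1ccc(OCc2ccccc2)cc1 | intermediate
17 | 2,5-bis[4-(benzyloxy)phenyl]benzene-1,3-diol | Oc1cc(-c2ccc(OCc3ccccc3)cc2)cc(O)c1-c1ccc(OCc2ccccc2)cc1 | intermediate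
18 | 3,6-bis[4-(benzyloxy)phenyl]-2-hydroxycyclohexa-2,5-diene-1,4-dione | OC1=C(c2ccc(OCc3ccccc3)cc2)C(=O)C=C(c2ccc(OCc3ccccc3)cc2)C1=O | intermediate
19 | 2,5-bis[4-(benzyloxy)phenyl]-3,6-dioxocyclohexa-1,4-dien-1-yl acetate | CC(=O)OC1=C(c2ccc(OCc3ccccc3)cc2)C(=O)C=C(c2ccc(OCc3ccccc3)cc2)C1=O | intermediate
20 | neonambiquinone A, 2,5-bis(4-hydroxyphenyl)-3,6-dioxocyclohexa-1,4-dien-1-yl acetate | CC(=O)OC1=C(c2ccc(O)cc2)C(=O)C=C(c2ccc(O)cc2)C1=O | target

## Step count and risk

Total steps: 8 (steps 1 and 2 give cyclobutenone 5, step 3 gives siloxyalkyne 11, steps 4 to 8 are common). Longest linear sequence: 7 steps (1, 2, 4, 5, 6, 7, 8, from alkyne 1).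

Risk at step 4, the key step. The most likely failure is loss of the siloxyalkyne before it is captured. The aryl group slows attack of 11 on the ketene, so thermal silyl migration in 11 to a silylketene, adventitious hydrolysis, or self-condensation of the unhindered vinylketene 12 may outrun the bimolecular [2+2] step. Acylation of the product phenol by 12 is a second drain. The fallback for step 4 generates the same vinylketene in the cold; it sets out from 5 and returns at 16 by way of 13. Heating 5 in aqueous dioxane should trap 12 with water as 3-[4-(benzyloxy)phenyl]but-3-enoic acid F1 and oxalyl chloride in CH2Cl2 then converts F1 into 3-[4-(benzyloxy)phenyl]but-3-enoyl chloride F2 for the ketene release. Dehydrochlorination of F2 with Et3N at 0 °C to rt in the presence of 11 should release 12 at a temperature where 11 is safe and give 13, which is then warmed alone in toluene to 16.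

Risk at step 8. The most likely failure is transfer of the acetyl group out of the vinylogous anhydride during the quench, or addition of the HCl formed to C5 of the Lewis-acid-activated quinone. The fallback for step 8 replaces Lewis-acid cleavage by reduction and reoxidation; it sets out from 19 and returns at 20. Hydrogenolysis (H2, Pd/C, EtOAc) should remove both benzyl groups and reduce the quinone to give the hydroquinone 2,5-dihydroxy-3,6-bis(4-hydroxyphenyl)phenyl acetate F3 and air then reoxidises F3 to 20. The medium stays neutral and the exposure short, to hold back acetyl migration to the neighbouring hydroquinone oxygen.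

Risk at step 6. The most likely failure is over-oxidation or oxidative coupling of the very electron-rich diol, or incomplete conversion because the lipophilic terphenyl dissolves poorly in aqueous acetone. A two-phase CH2Cl2–water system with Bu4NHSO4 is the first adjustment. The fallback for step 6 changes the order of events; it sets out from 16 and returns at 18. The less electron-rich monophenol 16 is oxidised with ON(SO3K)2 at its free para position to 3,6-bis[4-(benzyloxy)phenyl]-2-[(triisopropylsilyl)oxy]cyclohexa-2,5-diene-1,4-dione F4 and the vinylogous silyl ester of F4 is then cleaved with Bu4NF buffered with AcOH to give 18. This gives up the regiochemical degeneracy of 17 and relies on the para preference of the oxidant.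

Risk at step 3. The most likely failures are incomplete carbenoid rearrangement, butyl addition to the transient ketone, or benzylic metalation of the benzyl ether by excess alkyllithium. The fallback for step 3 makes the ynolate by oxidation instead of homologation; it sets out from 1 and returns at 11 by way of 10. Deprotonation of 1 with n-BuLi gives lithium [4-(benzyloxy)phenyl]ethynide F5 and oxidation of F5 with LiOOt-Bu, made in the flask from t-BuOOH and LiN(SiMe3)2, gives ynolate 10, which is silylated with i-Pr3SiOSO2CF3 to 11. This variant draws both halves of the ring from the single alkyne 1.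

Risk at step 1. The most likely failure is oligomerisation of the electron-rich arylalkyne, or rearrangement of the dichlorocyclobutenone, promoted by the ZnCl2 that accumulates. The fallback for step 1 uses a keteniminium salt in place of the ketene; it sets out from 1 and returns at 5, bypassing 4 and step 2. N,N-Dimethylacetamide, (CF3SO2)2O and 2,4,6-collidine in 1,2-dichloroethane generate N-ethenylidene-N-methylmethanaminium trifluoromethanesulfonate F6 as the keteniminium salt. The [2+2] cycloaddition of F6 with 1 gives N-{3-[4-(benzyloxy)phenyl]cyclobut-2-en-1-ylidene}-N-methylmethanaminium trifluoromethanesulfonate F7 and aqueous NaHCO3 then hydrolyses F7 to 5.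

## Further compounds

F1 | step 4 | 3-[4-(benzyloxy)phenyl]but-3-enoic acid | C=C(CC(=O)O)c1ccc(OCc2ccccc2)cc1
F2 | step 4 | 3-[4-(benzyloxy)phenyl]but-3-enoyl chloride | C=C(CC(=O)Cl)c1ccc(OCc2ccccc2)cc1
F3 | step 8 | 2,5-dihydroxy-3,6-bis(4-hydroxyphenyl)phenyl acetate | CC(=O)Oc1c(O)c(-c2ccc(O)cc2)cc(O)c1-c1ccc(O)cc1
F4 | step 6 | 3,6-bis[4-(benzyloxy)phenyl]-2-[(triisopropylsilyl)oxy]cyclohexa-2,5-diene-1,4-dione | CC(C)[Si](OC1=C(c2ccc(OCc3ccccc3)cc2)C(=O)C=C(c2ccc(OCc3ccccc3)cc2)C1=O)(C(C)C)C(C)C
F5 | step 3 | lithium [4-(benzyloxy)phenyl]ethynide | [Li+].[C-]#Cc1ccc(OCc2ccccc2)cc1
F6 | step 1 | N-ethenylidene-N-methylmethanaminium trifluoromethanesulfonate | C=C=[N+](C)C.[O-]S(=O)(=O)C(F)(F)F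
F7 | step 1 | N-{3-[4-(benzyloxy)phenyl]cyclobut-2-en-1-ylidene}-N-methylmethanaminium trifluoromethanesulfonate | C[N+](C)=C1C=C(c2ccc(OCc3ccccc3)cc2)C1.[O-]S(=O)(=O)C(F)(F)F
A1 | alternative 1 | 3-[4-(benzyloxy)phenyl]-4-methoxy-5-(phenylsulfonyl)furan-2(5H)-one | COC1=C(c2ccc(OCc3ccccc3)cc2)C(=O)OC1S(=O)(=O)c1ccccc1
A2 | alternative 1 | 1-(benzyloxy)-4-[(E)-2-nitroethenyl]benzene | O=[N+]([O-])/C=C/c1ccc(OCc2ccccc2)cc1
A3 | alternative 1 | 3,6-bis[4-(benzyloxy)phenyl]-2-methoxycyclohexa-2,5-diene-1,4-dione | COC1=C(c2ccc(OCc3ccccc3)cc2)C(=O)C=C(c2ccc(OCc3ccccc3)cc2)C1=O
A4 | alternative 2 | 1-[4-(benzyloxy)phenyl]propane-1,2-dione | CC(=O)C(=O)c1ccc(OCc2ccccc2)cc1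
A5 | alternative 2 | 2,5-bis[4-(benzyloxy)phenyl]cyclohexa-2,5-diene-1,4-dione | O=C1C=C(c2ccc(OCc3ccccc3)cc2)C(=O)C=C1c1ccc(OCc2ccccc2)cc1
A6 | alternative 3 | pentacarbonyl[{1-[4-(benzyloxy)phenyl]ethenyl}(methoxy)methylidene]chromium, (CO)5Cr=C(OMe)C(=CH2)Ar | COC(=[Cr])C(=C)c1ccc(OCc2ccccc2)cc1.[C-]#[O+].[C-]#[O+].[C-]#[O+].[C-]#[O+].[C-]#[O+]
A7 | alternative 3 | 2,5-bis[4-(benzyloxy)phenyl]-4-methoxyphenol | COc1cc(-c2ccc(OCc3ccccc3)cc2)c(O)cc1-c1ccc(OCc2ccccc2)cc1
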